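**Plan**

Ring numbering used in the text (not the IUPAC locants of the names): C1 carries the CH2O–coumarin arm, C2 the gem-dimethyl group, C3 the acetate, C4 and C5 are the ring CH2 groups, C6 carries the exocyclic methylene.
The retrosynthesis cuts, in order, the aryl ether O–CH2 bond (umbelliferone), the acetate, the ring bond C4–C5, the C6=CH2 and C6–C5 bonds (ester carbon plus two Me3SiCH2 units) and the C1–CH2O bond (formaldehyde).
The feature behind the key step: C4–C5 of the cyclohexane is a CH2–CH2 bond between the carbon next to oxygen-bearing C3 and the carbon allylic to the C6 methylene. The opened ring is therefore a 1,5-diene made of a C3=C4 methyl enol ether and a C6=C5 allylsilane, and anodic oxidation joins their two unsubstituted termini.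
Forward, the C6–C1–C2–C3–C4 chain comes from 3,3-dimethylpent-4-enoic acid and is functionalised in open-chain form (steps 1–9); the only carbocycle closes in step 10; the coumarin is attached last.
Stereochemistry: C1 is set by an Evans hydroxymethylation directed by (R)-4-benzyloxazolidinone; C3 is set by substrate-controlled borohydride reduction of the C3 ketone (equatorial alcohol, cis to the C1 arm).

Key step: step 10

**Route**

Step 1
Reactants: 1 3,3-dimethylpent-4-enoic acid; 2 (R)-4-benzyl-1,3-oxazolidin-2-one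
Product: 4 (4R)-4-benzyl-3-(3,3-dimethylpent-4-enoyl)-1,3-oxazolidin-2-one, via mixed pivalic anhydride 3 (not isolated)
Conditions: PivCl, Et3N, THF, −20 °C; then LiCl, 2, −20 °C → rt
Reagents that add atoms: none
Why: Standard N-acylation of an oxazolidinone through the mixed pivalic anhydride, which is attacked at its less hindered carbonyl.

Step 2
Reactants: 4 (4R)-4-benzyl-3-(3,3-dimethylpent-4-enoyl)-1,3-oxazolidin-2-one
Product: 5 (4R)-4-benzyl-3-[(2S)-2-(hydroxymethyl)-3,3-dimethylpent-4-enoyl]-1,3-oxazolidin-2-one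
Conditions: TiCl4, iPr2NEt, CH2Cl2, 0 °C; then 1,3,5-trioxane, TiCl4, 0 °C
Reagents that add atoms: 1,3,5-trioxane, C1OCOCO1
Why: Evans titanium-enolate hydroxymethylation, in which the chelated Z enolate is attacked by TiCl4-activated formaldehyde on the face away from the benzyl group, so the R auxiliary should set the 2S centre (ring carbon C1).

Step 3
Reactants: 5 (4R)-4-benzyl-3-[(2S)-2-(hydroxymethyl)-3,3-dimethylpent-4-enoyl]-1,3-oxazolidin-2-one
Product: 6 (4R)-4-benzyl-3-[(2S)-2-{[tert-butyl(diphenyl)silyl]oxymethyl}-3,3-dimethylpent-4-enoyl]-1,3-oxazolidin-2-one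
Conditions: TBDPSCl, imidazole, DMF, rt
Reagents that add atoms: tert-butyl(chloro)diphenylsilane, CC(C)(C)[Si](Cl)(c1ccccc1)c1ccccc1
Why: Standard silylation of a primary alcohol, with the tert-butyldiphenylsilyl group chosen because it must survive the acidic Tsuji–Wacker, ketalisation and ketal hydrolysis steps.

Step 4
Reactants: 6 (4R)-4-benzyl-3-[(2S)-2-{[tert-butyl(diphenyl)silyl]oxymethyl}-3,3-dimethylpent-4-enoyl]-1,3-oxazolidin-2-one
Product: 8 (2S)-2-{[tert-butyl(diphenyl)silyl]oxymethyl}-3,3-dimethylpent-4-enoic acid, via peroxy acid 7 (not isolated)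
Conditions: LiOH, H2O2, THF/H2O, 0 °C; then aq Na2SO3; 1 M HCl to pH 3
Reagents that add atoms: hydrogen peroxide (as LiOOH), OO
Why: Lithium hydroperoxide cleavage of an Evans imide attacks the exocyclic carbonyl even in hindered cases, and sulfite reduction of the peroxy acid should give the acid without epimerisation.

Step 5
Reactants: 8 (2S)-2-{[tert-butyl(diphenyl)silyl]oxymethyl}-3,3-dimethylpent-4-enoic acid
Product: 9 methyl (2S)-2-{[tert-butyl(diphenyl)silyl]oxymethyl}-3,3-dimethylpent-4-enoate
Conditions: MeI, K2CO3, DMF, rt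
Reagents that add atoms: iodomethane, CI
Why: SN2 O-alkylation of the carboxylate esterifies the hindered acid without acid and without touching the alpha centre.

Step 6
Reactants: 9 methyl (2S)-2-{[tert-butyl(diphenyl)silyl]oxymethyl}-3,3-dimethylpent-4-enoate
Product: 10 methyl (2S)-2-{[tert-butyl(diphenyl)silyl]oxymethyl}-3,3-dimethyl-4-oxopentanoate
Conditions: PdCl2 (cat.), CuCl, O2 (1 atm), DMF/H2O, rt → 40 °C
Reagents that add atoms: water, O
Why: Tsuji–Wacker oxidation of a terminal alkene gives the Markovnikov methyl ketone, and a vinyl group on a quaternary carbon in a gamma,delta-unsaturated ester reacts slowly but with the same regiochemistry.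

Step 7
Reactants: 10 methyl (2S)-2-{[tert-butyl(diphenyl)silyl]oxymethyl}-3,3-dimethyl-4-oxopentanoate
Product: 11 methyl (2S)-2-{[tert-butyl(diphenyl)silyl]oxymethyl}-4,4-dimethoxy-3,3-dimethylpentanoate
Conditions: HC(OMe)3, MeOH, TsOH·H2O (cat.), rt; Et3N quench
Reagents that add atoms: trimethyl orthoformate, COC(OC)OC; methanol, CO
Why: Acid-catalysed ketalisation driven by the orthoformate as water scavenger converts even a pinacolone-type ketone into its dimethyl ketal, which masks the ketone for step 8 and is the enol ether precursor.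

Step 8
Reactants: 11 methyl (2S)-2-{[tert-butyl(diphenyl)silyl]oxymethyl}-4,4-dimethoxy-3,3-dimethylpentanoate; 12 (trimethylsilyl)methylmagnesium chloride
Product: 14 tert-butyl{[(2R)-4,4-dimethoxy-3,3-dimethyl-2-[3-(trimethylsilyl)prop-1-en-2-yl]pentyl]oxy}diphenylsilane, via bis(silylmethyl) carbinol 13 (not isolated)
Conditions: 12 (excess), CeCl3, THF, −78 °C → rt; aq NaHCO3 work-up; then KH, THF, 0 °C
Reagents that add atoms: none
Why: Double addition of the weakly basic organocerium reagent to the ester followed by Peterson elimination of the resulting carbinol is the standard ester-to-allylsilane conversion, and the base-induced elimination spares the ketal.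

Step 9
Reactants: 14 tert-butyl{[(2R)-4,4-dimethoxy-3,3-dimethyl-2-[3-(trimethylsilyl)prop-1-en-2-yl]pentyl]oxy}diphenylsilane
Product: 15 tert-butyl{[(2R)-4-methoxy-3,3-dimethyl-2-[3-(trimethylsilyl)prop-1-en-2-yl]pent-4-en-1-yl]oxy}diphenylsilane
Conditions: TMSOTf, iPr2NEt, CH2Cl2, −20 °C → rt; purification on Et3N-deactivated silica
Reagents that add atoms: none
Why: In this standard ketal-to-enol-ether elimination the silyl triflate ionises the ketal and the amine deprotonates the only enolisable carbon (the methyl group, the other alpha carbon being quaternary), which should outpace the geometrically disfavoured 5-endo attack of the allylsilane on the oxocarbenium ion.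

Step 10
Reactants: 15 tert-butyl{[(2R)-4-methoxy-3,3-dimethyl-2-[3-(trimethylsilyl)prop-1-en-2-yl]pent-4-en-1-yl]oxy}diphenylsilane
Product: 16 tert-butyl{[(1S)-3,3-dimethoxy-2,2-dimethyl-6-methylidenecyclohexyl]methoxy}diphenylsilane
Conditions: RVC anode, Pt cathode, undivided cell, constant current (2.2 F/mol), 0.1 M LiClO4, 2,6-lutidine, MeOH/CH2Cl2 (1:4), rt
Reagents that add atoms: methanol, CO
Why: Proposed new method: one-electron oxidation at the anode of either electron-rich olefin of the 2-methoxy-1,5-diene gives a radical cation that is captured by the other olefin through bonding of the unsubstituted termini C4 and C5, leaving an oxocarbenium ion at C3 and a tertiary beta-silyl radical at C6; a second electron transfer, loss of the silyl group to methanol and methanol addition at C3 then give the exocyclic methylene and the dimethyl ketal. The closest known reactions are the intramolecular anodic coupling of enol ether radical cations with allylsilanes and the 1,6-closure of 1,5-diene radical cations, neither of which has been shown with both olefins ending inside the new ring. The cyclohexane closes in 6-endo-trig mode with respect to each olefin. No stereocentre is formed, and C1 carries no group that is oxidised or deprotonated under these conditions, so its configuration should be kept. The step needs ring closure to outrun methanol capture of the radical cation and oxidative desilylation: the gem-dimethyl group at C2 holds the termini together (Thorpe–Ingold effect), only terminus-to-terminus bonding places charge and spin on stabilised carbons, and the low methanol content with 2,6-lutidine buffer limits solvolysis.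

Step 11
Reactants: 16 tert-butyl{[(1S)-3,3-dimethoxy-2,2-dimethyl-6-methylidenecyclohexyl]methoxy}diphenylsilane
Product: 17 (3S)-3-{[tert-butyl(diphenyl)silyl]oxymethyl}-2,2-dimethyl-4-methylidenecyclohexan-1-one
Conditions: PPTS (cat.), acetone/H2O, rt
Reagents that add atoms: water, O
Why: Mild acid hydrolysis of a dimethyl ketal frees the ketone, while the silyl ether and the non-conjugated exocyclic alkene should be untouched.

Step 12
Reactants: 17 (3S)-3-{[tert-butyl(diphenyl)silyl]oxymethyl}-2,2-dimethyl-4-methylidenecyclohexan-1-one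
Product: 18 (1R,3S)-3-{[tert-butyl(diphenyl)silyl]oxymethyl}-2,2-dimethyl-4-methylidenecyclohexan-1-ol
Conditions: NaBH4, MeOH, −20 → 0 °C
Reagents that add atoms: none
Why: Borohydride reduction of a 2,2-dimethylcyclohexanone proceeds by axial attack on the face opposite the C1 arm (substrate control, as in 4,4-dimethyl-3-keto terpenoids), which should give the equatorial alcohol cis to the silyloxymethyl group, that is, the 1R carbinol centre.

Step 13
Reactants: 18 (1R,3S)-3-{[tert-butyl(diphenyl)silyl]oxymethyl}-2,2-dimethyl-4-methylidenecyclohexan-1-ol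
Product: 19 (1R,3S)-3-{[tert-butyl(diphenyl)silyl]oxymethyl}-2,2-dimethyl-4-methylidenecyclohexyl acetate
Conditions: Ac2O, pyridine, DMAP (cat.), CH2Cl2, rt
Reagents that add atoms: acetic anhydride, CC(=O)OC(C)=O
Why: DMAP-catalysed acetylation of a secondary alcohol with retention at the carbinol carbon.

Step 14
Reactants: 19 (1R,3S)-3-{[tert-butyl(diphenyl)silyl]oxymethyl}-2,2-dimethyl-4-methylidenecyclohexyl acetate
Product: 20 (1R,3S)-3-(hydroxymethyl)-2,2-dimethyl-4-methylidenecyclohexyl acetate
Conditions: HF·pyridine, pyridine/THF, 0 °C → rt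
Reagents that add atoms: none
Why: Fluoride cleavage of the silyl ether under buffered, non-basic conditions leaves the acetate in place and avoids acyl migration.

Step 15
Reactants: 20 (1R,3S)-3-(hydroxymethyl)-2,2-dimethyl-4-methylidenecyclohexyl acetate; 21 umbelliferone (7-hydroxy-2H-chromen-2-one)
Product: 22 (1R,3S)-2,2-dimethyl-4-methylidene-3-{[(2-oxo-2H-chromen-7-yl)oxy]methyl}cyclohexyl acetate
Conditions: PPh3, DIAD, THF, 0 °C → rt
Reagents that add atoms: none
Why: Mitsunobu etherification of a primary alcohol with an acidic phenol forms the aryl ether at a carbon that is not a stereocentre, under neutral conditions that spare the acetate, the lactone and the allylic C1–H.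

**Compound list**

1 | 3,3-dimethylpent-4-enoic acid | C=CC(C)(C)CC(=O)O | starting material
2 | (R)-4-benzyl-1,3-oxazolidin-2-one | O=C1N[C@H](Cc2ccccc2)CO1 | starting material
3 | 2,2-dimethylpropanoic 3,3-dimethylpent-4-enoic anhydride | C=CC(C)(C)CC(=O)OC(=O)C(C)(C)C | intermediate
4 | (4R)-4-benzyl-3-(3,3-dimethylpent-4-enoyl)-1,3-oxazolidin-2-one | C=CC(C)(C)CC(=O)N1[C@H](Cc2ccccc2)COC1=O | intermediate
5 | (4R)-4-benzyl-3-[(2S)-2-(hydroxymethyl)-3,3-dimethylpent-4-enoyl]-1,3-oxazolidin-2-one | C=CC(C)(C)[C@@H](CO)C(=O)N1[C@H](Cc2ccccc2)COC1=O | intermediate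
6 | (4R)-4-benzyl-3-[(2S)-2-{[tert-butyl(diphenyl)silyl]oxymethyl}-3,3-dimethylpent-4-enoyl]-1,3-oxazolidin-2-one | C=CC(C)(C)[C@@H](CO[Si](c1ccccc1)(c1ccccc1)C(C)(C)C)C(=O)N1[C@H](Cc2ccccc2)COC1=O | intermediate
7 | (2S)-2-{[tert-butyl(diphenyl)silyl]oxymethyl}-3,3-dimethylpent-4-eneperoxoic acid | C=CC(C)(C)[C@@H](CO[Si](c1ccccc1)(c1ccccc1)C(C)(C)C)C(=O)OO | intermediate
8 | (2S)-2-{[tert-butyl(diphenyl)silyl]oxymethyl}-3,3-dimethylpent-4-enoic acid | C=CC(C)(C)[C@@H](CO[Si](c1ccccc1)(c1ccccc1)C(C)(C)C)C(=O)O | intermediate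
9 | methyl (2S)-2-{[tert-butyl(diphenyl)silyl]oxymethyl}-3,3-dimethylpent-4-enoate | C=CC(C)(C)[C@@H](CO[Si](c1ccccc1)(c1ccccc1)C(C)(C)C)C(=O)OC | intermediate
10 | methyl (2S)-2-{[tert-butyl(diphenyl)silyl]oxymethyl}-3,3-dimethyl-4-oxopentanoate | CC(=O)C(C)(C)[C@@H](CO[Si](c1ccccc1)(c1ccccc1)C(C)(C)C)C(=O)OC | intermediate
11 | methyl (2S)-2-{[tert-butyl(diphenyl)silyl]oxymethyl}-4,4-dimethoxy-3,3-dimethylpentanoate | COC(C)(OC)C(C)(C)[C@@H](CO[Si](c1ccccc1)(c1ccccc1)C(C)(C)C)C(=O)OC | intermediate
12 | (trimethylsilyl)methylmagnesium chloride | C[Si](C)(C)C[Mg]Cl | starting material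
13 | (3S)-3-{[tert-butyl(diphenyl)silyl]oxymethyl}-5,5-dimethoxy-4,4-dimethyl-1-(trimethylsilyl)-2-[(trimethylsilyl)methyl]hexan-2-ol | COC(C)(OC)C(C)(C)[C@@H](CO[Si](c1ccccc1)(c1ccccc1)C(C)(C)C)C(O)(C[Si](C)(C)C)C[Si](C)(C)C | intermediate
14 | tert-butyl{[(2R)-4,4-dimethoxy-3,3-dimethyl-2-[3-(trimethylsilyl)prop-1-en-2-yl]pentyl]oxy}diphenylsilane | COC(C)(OC)C(C)(C)[C@@H](CO[Si](c1ccccc1)(c1ccccc1)C(C)(C)C)C(=C)C[Si](C)(C)C | intermediate
15 | tert-butyl{[(2R)-4-methoxy-3,3-dimethyl-2-[3-(trimethylsilyl)prop-1-en-2-yl]pent-4-en-1-yl]oxy}diphenylsilane | C=C(OC)C(C)(C)[C@@H](CO[Si](c1ccccc1)(c1ccccc1)C(C)(C)C)C(=C)C[Si](C)(C)C | intermediate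
16 | tert-butyl{[(1S)-3,3-dimethoxy-2,2-dimethyl-6-methylidenecyclohexyl]methoxy}diphenylsilane | C=C1CCC(OC)(OC)C(C)(C)[C@H]1CO[Si](c1ccccc1)(c1ccccc1)C(C)(C)C | intermediate
17 | (3S)-3-{[tert-butyl(diphenyl)silyl]oxymethyl}-2,2-dimethyl-4-methylidenecyclohexan-1-one | C=C1CCC(=O)C(C)(C)[C@H]1CO[Si](c1ccccc1)(c1ccccc1)C(C)(C)C | intermediate
18 | (1R,3S)-3-{[tert-butyl(diphenyl)silyl]oxymethyl}-2,2-dimethyl-4-methylidenecyclohexan-1-ol | C=C1CC[C@@H](O)C(C)(C)[C@H]1CO[Si](c1ccccc1)(c1ccccc1)C(C)(C)C | intermediate
19 | (1R,3S)-3-{[tert-butyl(diphenyl)silyl]oxymethyl}-2,2-dimethyl-4-methylidenecyclohexyl acetate | C=C1CC[C@@H](OC(C)=O)C(C)(C)[C@H]1CO[Si](c1ccccc1)(c1ccccc1)C(C)(C)C | intermediate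
20 | (1R,3S)-3-(hydroxymethyl)-2,2-dimethyl-4-methylidenecyclohexyl acetate | C=C1CC[C@@H](OC(C)=O)C(C)(C)[C@H]1CO | intermediate
21 | umbelliferone (7-hydroxy-2H-chromen-2-one) | O=c1ccc2ccc(O)cc2o1 | starting material
22 | (1R,3S)-2,2-dimethyl-4-methylidene-3-{[(2-oxo-2H-chromen-7-yl)oxy]methyl}cyclohexyl acetate | C=C1CC[C@@H](OC(C)=O)C(C)(C)[C@H]1COc1ccc2ccc(=O)oc2c1 | target

**Step count and risks**

Total step count: 15. Longest linear sequence: 15 steps (from acid 1).

Steps most likely to fail:

Step 10 (anodic ring closure). Methanol capture of the radical cation, oxidative loss of the silyl group before cyclisation, or Cope-type ring opening of the cyclised radical cation may outrun the wanted C4–C5 bond formation and trapping. Fallback by known chemistry, making the same bond by intramolecular enolate alkylation: setting out from ketal 14, hydrolysis with PPTS in wet acetone should give (4R)-4-{[tert-butyl(diphenyl)silyl]oxymethyl}-3,3-dimethyl-5-[(trimethylsilyl)methyl]hex-5-en-2-one F1. Bromodesilylation with NBS in CH2Cl2 at −78 °C (electrophilic attack at the alkene terminus with loss of silicon) should then give (4R)-5-(bromomethyl)-4-{[tert-butyl(diphenyl)silyl]oxymethyl}-3,3-dimethylhex-5-en-2-one F2. LDA in THF at −78 °C forms the only possible enolate, at the methyl group, which should close the ring by 6-(enolendo)-exo-tet C-alkylation; direct and allylic displacement give the same product. This comes back to the route at ketone 17, bypassing 15 and 16.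

Step 8 (ester to allylsilane). The second addition to the very hindered ester may stall at the alpha-silyl ketone enolate stage. Fallback by enol triflate cross-coupling: setting out from ester 11, Me3SiCH2Li (2 equiv) followed by methanol (single addition, then desilylation of the alpha-silyl ketone) should give (3S)-3-{[tert-butyl(diphenyl)silyl]oxymethyl}-5,5-dimethoxy-4,4-dimethylhexan-2-one F3. Kinetic deprotonation at the methyl group with KHMDS and trapping with PhNTf2 at −78 °C should give (3S)-3-{[tert-butyl(diphenyl)silyl]oxymethyl}-5,5-dimethoxy-4,4-dimethylhex-1-en-2-yl trifluoromethanesulfonate F4. Kumada coupling with 12 under Pd(PPh3)4 catalysis in THF then comes back to the route at allylsilane 14.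

Step 9 (ketal to enol ether). While the ketal is ionised, the allylsilane may be consumed by intermolecular allylation of the oxocarbenium ion or by protodesilylation. Fallback by changing the order, so that the enol ether exists before the allylsilane: setting out from ester 11, the same TMSOTf/iPr2NEt elimination should give methyl (2S)-2-{[tert-butyl(diphenyl)silyl]oxymethyl}-4-methoxy-3,3-dimethylpent-4-enoate F5. Addition of 12/CeCl3 with a basic work-up should give (3S)-3-{[tert-butyl(diphenyl)silyl]oxymethyl}-5-methoxy-4,4-dimethyl-1-(trimethylsilyl)-2-[(trimethylsilyl)methyl]hex-5-en-2-ol F6. Peterson elimination with KH in THF then comes back to the route at enol ether 15, bypassing 14.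

Further compounds
F1 | step 10 | (4R)-4-{[tert-butyl(diphenyl)silyl]oxymethyl}-3,3-dimethyl-5-[(trimethylsilyl)methyl]hex-5-en-2-one | CC(=O)C(C)(C)[C@@H](CO[Si](c1ccccc1)(c1ccccc1)C(C)(C)C)C(=C)C[Si](C)(C)C
F2 | step 10 | (4R)-5-(bromomethyl)-4-{[tert-butyl(diphenyl)silyl]oxymethyl}-3,3-dimethylhex-5-en-2-one | CC(=O)C(C)(C)[C@@H](CO[Si](c1ccccc1)(c1ccccc1)C(C)(C)C)C(=C)CBr
F3 | step 8 | (3S)-3-{[tert-butyl(diphenyl)silyl]oxymethyl}-5,5-dimethoxy-4,4-dimethylhexan-2-one | COC(C)(OC)C(C)(C)[C@@H](CO[Si](c1ccccc1)(c1ccccc1)C(C)(C)C)C(C)=O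
F4 | step 8 | (3S)-3-{[tert-butyl(diphenyl)silyl]oxymethyl}-5,5-dimethoxy-4,4-dimethylhex-1-en-2-yl trifluoromethanesulfonate | COC(C)(OC)C(C)(C)[C@@H](CO[Si](c1ccccc1)(c1ccccc1)C(C)(C)C)C(=C)OS(=O)(=O)C(F)(F)F
F5 | step 9 | methyl (2S)-2-{[tert-butyl(diphenyl)silyl]oxymethyl}-4-methoxy-3,3-dimethylpent-4-enoate | C=C(OC)C(C)(C)[C@@H](CO[Si](c1ccccc1)(c1ccccc1)C(C)(C)C)C(=O)OC
F6 | step 9 | (3S)-3-{[tert-butyl(diphenyl)silyl]oxymethyl}-5-methoxy-4,4-dimethyl-1-(trimethylsilyl)-2-[(trimethylsilyl)methyl]hex-5-en-2-ol | C=C(OC)C(C)(C)[C@@H](CO[Si](c1ccccc1)(c1ccccc1)C(C)(C)C)C(O)(C[Si](C)(C)C)C[Si](C)(C)C
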